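**Assumptions (one line each):** the target has no stereocentres, so there is no enantiomer to set. In step 4 the aroyl radical is assumed to add mainly at C‑5 of toluquinone, para to the methyl group.

## Retrosynthetic overview
1. Acredinone B (**1**) is disconnected at the ring‑B C(=O)–aryl bond. It comes from radical hydroacylation of quinone monoketal **2** with arylacetaldehyde **3**, followed by loss of MeOH, which aromatises ring B with the OMe/OH pattern already set.
2. Aldehyde **3** comes from acetal **5**, which is made by radical addition of the •CH2CH(OMe)2 radical (from bromoacetal **4**) to the same monoketal **2**. Both halves therefore come from one acceptor.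
3. **2** comes from PIDA/MeOH oxidation of phenol **6**, which comes from selective mono‑O‑methylation of hydroquinone **7**. **7** is made by photoacylation of toluquinone **8** with 2,6‑dimethoxybenzaldehyde **9**.
4. **8** comes from m‑cresol **10**. **9** comes from 1,3‑dimethoxybenzene **11**, which comes from resorcinol **12**.

## Route

**Step 1**
Reactants: **12** resorcinol
Product: **11** 1,3‑dimethoxybenzene
Conditions: Me2SO4 (2.5 equiv), K2CO3, acetone, reflux
Reagents that add atoms: dimethyl sulfate, COS(=O)(=O)OC (two CH3)
Why: Williamson double O‑methylation.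

**Step 2**
Reactants: **11**
Product: **9** 2,6‑dimethoxybenzaldehyde
Conditions: n‑BuLi, THF, 0 °C→rt; then DMF, 0 °C→rt
Reagents that add atoms: DMF, CN(C)C=O (supplies CHO)
Why: directed ortho‑metalation between the two OMe groups, then formylation.

**Step 3**
Reactants: **10** m‑cresol
Product: **8** 2‑methyl‑1,4‑benzoquinone
Conditions: Fremy's salt (2.2 equiv), aq. KH2PO4/Na2HPO4, acetone, rt
Reagents that add atoms: potassium nitrosodisulfonate, [O]N(S(=O)(=O)[O-])S(=O)(=O)[O-].[K+].[K+] (oxygen donor)
Why: Teuber oxidation of a phenol with a free para position to the p‑quinone.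

**Step 4**
Reactants: **8** and **9** (2.5 equiv)
Product: **7** (2,6‑dimethoxyphenyl)(2,5‑dihydroxy‑4‑methylphenyl)methanone
Conditions: hv (400 nm), MeCN, rt, N2, 24 h; Na2S2O4 workup
Reagents that add atoms: none
Why: photoacylation of a quinone; the triplet quinone abstracts the aldehyde H, the aroyl radical combines at C‑5 (para to Me), and the product is the hydroquinone.

**Step 5**
Reactants: **7**
Product: **6** (2‑hydroxy‑5‑methoxy‑4‑methylphenyl)(2,6‑dimethoxyphenyl)methanone
Conditions: Me2SO4 (1.0 equiv), K2CO3, acetone, 45 °C
Reagents that add atoms: dimethyl sulfate, COS(=O)(=O)OC (one CH3)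
Why: chemoselective Williamson alkylation of the non‑chelated OH (next to Me), leaving the OH that is H‑bonded to the ketone untouched.

**Step 6**
Reactants: **6**
Product: **2** 2‑aroyl‑4,4‑dimethoxy‑5‑methylcyclohexa‑2,5‑dienone (quinone monoketal)
Conditions: PhI(OAc)2 (1.2 equiv), MeOH, 0 °C→rt, 1 h
Reagents that add atoms: methanol, CO (adds one OMe)
Why: hypervalent‑iodine oxidative ketalisation of a 4‑methoxyphenol. This fixes which oxygen will become OMe and which OH, and C‑6 becomes a doubly activated acceptor site.

**Step 7**
Reactants: **2** and **4** bromoacetaldehyde dimethyl acetal (3 equiv)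
Product: **5** aryl‑acetaldehyde dimethyl acetal
Conditions: (Me3Si)3SiH (1.5 equiv, syringe pump), AIBN, PhH, 80 °C; then TsOH·H2O, CH2Cl2, rt
Reagents that add atoms: none (the silane supplies only H)
Why: Proposed new method: the nucleophilic primary radical •CH2CH(OMe)2 (from Br abstraction by the silyl radical) adds to C‑6 of the monoketal, which is β to both the ring C=O and the aroyl C=O. The resulting 1,3‑dicarbonyl radical takes H from the silane, and acid‑promoted loss of MeOH aromatises the ring to the 1‑OMe/4‑OH pattern. The closest known reactions are Giese addition to 2‑acylenones and the aromatisation of quinone‑monoketal adducts.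

**Step 8**
Reactants: **5**
Product: **3** arylacetaldehyde
Conditions: 1 M HCl/THF (1:3), 40 °C, 2 h; use immediately
Reagents that add atoms: water, O
Why: acetal hydrolysis; the phenol is meta to CH2CHO, so benzofuran formation is not possible.

**Step 9**
Reactants: **2** (2 equiv) and **3** (1 equiv)
Product: **1** acredinone B
Conditions: TBADT (2 mol%), MeCN, 390 nm LEDs, 10 °C, 16 h; then TsOH·H2O (0.2 equiv), CH2Cl2, rt
Reagents that add atoms: none
Why: Proposed new method: decatungstate abstracts the aldehyde H to give the acyl radical ArCH2C(=O)•. This nucleophilic radical adds to C‑6 of **2**, and the stabilised adduct radical is reduced and protonated by the reduced decatungstate. Acid then eliminates MeOH to aromatise ring B, forming the ring‑B C(=O)–aryl bond and giving the target. The closest known reactions are TBADT hydroacylation of electron‑poor alkenes and photoacylation of quinones.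

## Compound list
1 | acredinone B | COc1cccc(OC)c1C(=O)c1c(O)cc(C)c(OC)c1CC(=O)c1c(OC)c(C)cc(O)c1C(=O)c1c(OC)cccc1OC | target
2 | 2‑(2,6‑dimethoxybenzoyl)‑4,4‑dimethoxy‑5‑methylcyclohexa‑2,5‑dienone | COC1(OC)C(C)=CC(=O)C(C(=O)c2c(OC)cccc2OC)=C1 | intermediate
3 | [2‑(2,6‑dimethoxybenzoyl)‑3‑hydroxy‑6‑methoxy‑5‑methylphenyl]acetaldehyde | COc1c(C)cc(O)c(C(=O)c2c(OC)cccc2OC)c1CC=O | intermediate
4 | bromoacetaldehyde dimethyl acetal | COC(CBr)OC | starting material
5 | dimethyl acetal of 3 | COc1c(C)cc(O)c(C(=O)c2c(OC)cccc2OC)c1CC(OC)OC | intermediate
6 | (2‑hydroxy‑5‑methoxy‑4‑methylphenyl)(2,6‑dimethoxyphenyl)methanone | COc1cc(C(=O)c2c(OC)cccc2OC)c(O)cc1C | intermediate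
7 | (2,6‑dimethoxyphenyl)(2,5‑dihydroxy‑4‑methylphenyl)methanone | Cc1cc(O)c(C(=O)c2c(OC)cccc2OC)cc1O | intermediate
8 | 2‑methyl‑1,4‑benzoquinone | CC1=CC(=O)C=CC1=O | intermediate
9 | 2,6‑dimethoxybenzaldehyde | COc1cccc(OC)c1C=O | intermediate
10 | m‑cresol | Cc1cccc(O)c1 | starting material
11 | 1,3‑dimethoxybenzene | COc1cccc(OC)c1 | intermediate
12 | resorcinol | Oc1cccc(O)c1 | starting material

**Totals:** 9 steps in total; longest linear sequence 8 steps (12→11→9→7→6→2→5→3→1).

## Three steps most likely to fail
1. **Step 9.** The arylacetyl radical can decarbonylate, or the benzylic C–H can be abstracted, and the new bond sits between two ortho‑substituted centres. Fallback: make the ring‑B methyl ketone from **2** by acetyl‑radical hydroacylation (CH3CHO), make the ring‑A aryl bromide from **2** by conjugate addition of bromide with aromatisation, and join them by Pd‑catalysed α‑arylation of the methyl ketone.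
2. **Step 4.** Acylation may give the wrong regioisomer (C‑6 instead of C‑5), or over‑acylate. Fallback: Vilsmeier formylation of 2,5‑dimethoxytoluene at C‑4, addition of 2,6‑dimethoxyphenyllithium, DMP oxidation, then BCl3 demethylation of the OMe ortho to the new ketone, which gives **6** directly.
3. **Step 7.** The radical addition to the hindered C‑6 (next to the ketal carbon) may lose out to premature reduction of the radical by the silane. Fallback: a polar Lewis‑acid Mukaiyama–Michael addition of the silyl ketene acetal of methyl acetate to **2**, aromatisation to the methyl arylacetate, then DIBAL‑H reduction to **3**.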